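**Retrosynthetic overview** (germacrane atom labels: C6 lactone carbinol, C7 ring fusion, C8 ester carbinol, C12 lactone carbonyl, C14 methyl ester, C15 hydroxymethyl)
1. The γ-lactone is closed last: its C6–O bond is made by dealkylative hydrolactonisation of the C5=C6 alkene of a ten-membered carbocycle by the tert-butyl acrylate on C7; desilylation of C15–O then gives the target.
2. The carbocycle (formed first) comes from ring-closing metathesis of two vinyl groups (C5=C6), giving a cis,cis-cyclodeca-1,6-diene.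
3. The metathesis substrate comes from an E-selective Horner–Wadsworth–Emmons union (C1=C10) of a western phosphonate and an eastern aldehyde.
4. West: C7–C8 by catalytic asymmetric chromium allylation of a phosphonate aldehyde with a pentadienoate bromide, then esterification with (R)-2-methylbutanoic acid. East: C4 by copper-catalysed asymmetric allylic alkylation.
5. Ring order: ten-membered carbocycle, then the five-membered lactone.

Assumption: (R)-2-methylbutanoic acid and (E)-but-2-ene-1,4-diol are bought; the ligand antipodes written in steps 3 and 9 are those expected to give the drawn configurations and would be exchanged for their mirror images if the observed sense is opposite.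

**Step 1**
Reactants: 1 (2E)-but-2-ene-1,4-diol
Product: 2 (2E)-4-[(tert-butyldiphenylsilyl)oxy]but-2-en-1-ol
Conditions: NaH (1.0 equiv), THF, 0 °C; then tBuPh2SiCl (1.0 equiv), rt
Reagents that add atoms: tert-butyl(chloro)diphenylsilane, CC(C)(C)[Si](Cl)(c1ccccc1)c1ccccc1
Why: O-silylation of the sparingly soluble monosodium alkoxide gives clean monoprotection of the symmetrical diol; no stereocentre is involved.

**Step 2**
Reactants: 2 (2E)-4-[(tert-butyldiphenylsilyl)oxy]but-2-en-1-ol
Product: 3 {[(2E)-4-bromobut-2-en-1-yl]oxy}(tert-butyl)diphenylsilane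
Conditions: CBr4, PPh3, CH2Cl2, 0 °C
Reagents that add atoms: tetrabromomethane, BrC(Br)(Br)Br
Why: Appel bromination replaces the primary allylic hydroxyl by SN2 without allylic transposition or loss of the E geometry.

**Step 3**
Reactants: 3 {[(2E)-4-bromobut-2-en-1-yl]oxy}(tert-butyl)diphenylsilane; 4 2-(2-bromoethyl)-1,3-dioxolane
Product: 6 2-[(3S)-3-{[(tert-butyldiphenylsilyl)oxy]methyl}pent-4-en-1-yl]-1,3-dioxolane, via Grignard reagent 5 (not isolated)
Conditions: Mg, Et2O, rt (4 → 5); then 3, CuBr·SMe2 (1 mol%), (R,R)-Taniaphos (1.2 mol%), CH2Cl2, −78 °C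
Reagents that add atoms: none
Why: Copper-catalysed asymmetric allylic alkylation (SN2') of an E-allylic bromide with a Grignard reagent delivers the alkyl group to the γ-carbon, and the chiral ferrocenyl diphosphine–copper complex sets the C4 stereocentre (3S here) by catalyst control.

**Step 4**
Reactants: 6 2-[(3S)-3-{[(tert-butyldiphenylsilyl)oxy]methyl}pent-4-en-1-yl]-1,3-dioxolane
Product: 7 (4S)-4-{[(tert-butyldiphenylsilyl)oxy]methyl}hex-5-enal
Conditions: 2 M HCl (aq), THF, rt
Reagents that add atoms: water, O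
Why: Acid-catalysed acetal hydrolysis frees the aldehyde while the silyl ether and the non-enolisable γ-stereocentre are untouched.

**Step 5**
Reactants: 8 methyl 2-(diethoxyphosphoryl)acetate; 9 3-bromoprop-1-ene
Product: 10 methyl 2-(diethoxyphosphoryl)pent-4-enoate
Conditions: NaH, THF, 0 °C → rt
Reagents that add atoms: none
Why: C-alkylation of the phosphonoacetate anion with an allylic halide (SN2); the new stereocentre is racemic and is destroyed in step 11.

**Step 6**
Reactants: 10 methyl 2-(diethoxyphosphoryl)pent-4-enoate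
Product: 12 methyl 2-(diethoxyphosphoryl)-4-oxobutanoate, via ozonide 11 (not isolated)
Conditions: O3, CH2Cl2, −78 °C; then PPh3, −78 °C → rt
Reagents that add atoms: ozone, [O-][O+]=O
Why: Ozonolysis with reductive work-up cleaves the only alkene to the aldehyde.

**Step 7**
Reactants: 13 prop-2-enal; 14 tert-butyl prop-2-enoate
Product: 15 tert-butyl 3-hydroxy-2-methylidenepent-4-enoate
Conditions: DABCO (20 mol%), 14 (3 equiv, neat), slow addition of 13, rt
Reagents that add atoms: none
Why: Morita–Baylis–Hillman reaction, in which the DABCO–acrylate zwitterion adds 1,2 to acrolein; the racemic carbinol becomes sp2 in step 8.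

**Step 8**
Reactants: 15 tert-butyl 3-hydroxy-2-methylidenepent-4-enoate
Product: 16 tert-butyl (2Z)-2-(bromomethyl)penta-2,4-dienoate
Conditions: PBr3 (0.4 equiv), Et2O, −10 °C → rt
Reagents that add atoms: phosphorus tribromide, BrP(Br)Br
Why: Bromination of a Morita–Baylis–Hillman alcohol with allylic transposition (SN2') gives the thermodynamically preferred 2Z bromide, with the vinyl group trans to the ester.

**Step 9**
Reactants: 12 methyl 2-(diethoxyphosphoryl)-4-oxobutanoate; 16 tert-butyl (2Z)-2-(bromomethyl)penta-2,4-dienoate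
Product: 18 1-tert-butyl 7-methyl (3R,4R)-6-(diethoxyphosphoryl)-3-ethenyl-4-hydroxy-2-methylideneheptanedioate, via trimethylsilyl ether 17 (not isolated)
Conditions: CrCl2 (10 mol%), (S,S)-3,6-di-tert-butyl-1,8-bis(4-isopropyl-4,5-dihydrooxazol-2-yl)carbazole (12 mol%), iPr2NEt (30 mol%), Mn (2 equiv), Me3SiCl (1.5 equiv), THF, 0 °C; then 0.5 M HCl (aq), 0 °C
Reagents that add atoms: none
Why: Catalytic asymmetric Nozaki–Hiyama–Kishi 2-(alkoxycarbonyl)allylation, in which the allylchromium from 16 attacks through its γ-carbon (C7) in a chair transition state so that the Z geometry gives the syn relation of the C8 hydroxyl and the C7 vinyl group (the isomeric pentadienyl species converges on the same diastereomer), while the chiral carbazole–bis(oxazoline) chromium complex selects the aldehyde face to set C7 and C8 (3R,4R here).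

**Step 10**
Reactants: 18 1-tert-butyl 7-methyl (3R,4R)-6-(diethoxyphosphoryl)-3-ethenyl-4-hydroxy-2-methylideneheptanedioate; 19 (2R)-2-methylbutanoic acid
Product: 21 1-tert-butyl 7-methyl (3R,4R)-6-(diethoxyphosphoryl)-3-ethenyl-2-methylidene-4-{[(2R)-2-methylbutanoyl]oxy}heptanedioate, via O-acylisourea 20 (not isolated)
Conditions: iPrN=C=NiPr (1.5 equiv), DMAP (10 mol%), CH2Cl2, 0 °C → rt
Reagents that add atoms: none
Why: Steglich esterification forms the acyl–oxygen bond with retention at C8, and catalytic DMAP at 0 °C leaves the α-stereocentre of the acid intact.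

**Step 11**
Reactants: 21 1-tert-butyl 7-methyl (3R,4R)-6-(diethoxyphosphoryl)-3-ethenyl-2-methylidene-4-{[(2R)-2-methylbutanoyl]oxy}heptanedioate; 7 (4S)-4-{[(tert-butyldiphenylsilyl)oxy]methyl}hex-5-enal
Product: 22 1-tert-butyl 7-methyl (3R,4R,6E)-6-[(4S)-4-{[(tert-butyldiphenylsilyl)oxy]methyl}hex-5-en-1-ylidene]-3-ethenyl-2-methylidene-4-{[(2R)-2-methylbutanoyl]oxy}heptanedioate
Conditions: LiCl, DBU, MeCN (0.5 M), 0 °C → rt
Reagents that add atoms: none
Why: Horner–Wadsworth–Emmons olefination under Masamune–Roush conditions gives the E trisubstituted enoate (chain trans to CO2Me), with the concentrated aldehyde outrunning 6-endo Michael addition to the hindered tert-butyl acrylate; the minor Z isomer is removed by chromatography.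

**Step 12**
Reactants: 22 1-tert-butyl 7-methyl (3R,4R,6E)-6-[(4S)-4-{[(tert-butyldiphenylsilyl)oxy]methyl}hex-5-en-1-ylidene]-3-ethenyl-2-methylidene-4-{[(2R)-2-methylbutanoyl]oxy}heptanedioate
Product: 23 methyl (1E,5S,6Z,8R,9R)-8-[3-(tert-butoxy)-3-oxoprop-1-en-2-yl]-5-{[(tert-butyldiphenylsilyl)oxy]methyl}-9-{[(2R)-2-methylbutanoyl]oxy}cyclodeca-1,6-diene-1-carboxylate
Conditions: second-generation Hoveyda–Grubbs catalyst [RuCl2(SIMes)(=CH–C6H4-2-OiPr)] (10 mol%), 1,4-benzoquinone (20 mol%), toluene (1 mM), 80 °C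
Reagents that add atoms: none
Why: Ring-closing metathesis joins the two monosubstituted vinyl groups far faster than the 1,1-disubstituted acrylate or the trisubstituted enoate can react, and the product is a cis,cis-cyclodeca-1,6-diene, the least strained cyclodecadiene, so the ring closes with Z geometry (an E isomer would give the same lactone in step 13 because C5 becomes CH2).

**Step 13**
Reactants: 23 methyl (1E,5S,6Z,8R,9R)-8-[3-(tert-butoxy)-3-oxoprop-1-en-2-yl]-5-{[(tert-butyldiphenylsilyl)oxy]methyl}-9-{[(2R)-2-methylbutanoyl]oxy}cyclodeca-1,6-diene-1-carboxylate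
Product: 24 methyl (3aS,4R,6E,10S,11aR)-10-{[(tert-butyldiphenylsilyl)oxy]methyl}-3-methylidene-4-{[(2R)-2-methylbutanoyl]oxy}-2-oxo-2,3,3a,4,5,8,9,10,11,11a-decahydrocyclodeca[b]furan-6-carboxylate
Conditions: [PtCl2(C2H4)]2 (5 mol%), P(C6H4-4-CF3)3 (10 mol%), Cl2CHCHCl2, 70 °C
Reagents that add atoms: none
Why: Proposed new method: platinum-catalysed dealkylative hydrolactonisation, in which the electrophilic divalent platinum centre binds the only electron-rich alkene (C5=C6), the tert-butyl ester carbonyl oxygen attacks C6 anti to platinum in a 5-exo mode from the conformer that keeps H7 eclipsed with the alkene and C8 outside (A(1,3) strain and the ring forbid the alternative), the tert-butoxy oxocarbenium ion loses 2-methylpropene and the released proton cleaves the C5–Pt bond, so the C6–O bond and the C6 stereocentre (11aR, trans ring fusion) are set by substrate control; the closest known reaction types are platinum-catalysed intramolecular hydroalkoxylation of γ-hydroxy alkenes, acid- or silver-catalysed hydrolactonisation of 4-alkenoic acids and π-acid-triggered dealkylative cyclisation of tert-butyl esters.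

**Step 14**
Reactants: 24 methyl (3aS,4R,6E,10S,11aR)-10-{[(tert-butyldiphenylsilyl)oxy]methyl}-3-methylidene-4-{[(2R)-2-methylbutanoyl]oxy}-2-oxo-2,3,3a,4,5,8,9,10,11,11a-decahydrocyclodeca[b]furan-6-carboxylate
Product: 25 methyl (3aS,4R,6E,10S,11aR)-10-(hydroxymethyl)-3-methylidene-4-{[(2R)-2-methylbutanoyl]oxy}-2-oxo-2,3,3a,4,5,8,9,10,11,11a-decahydrocyclodeca[b]furan-6-carboxylate
Conditions: HF·pyridine, pyridine/THF, 0 °C → rt
Reagents that add atoms: none
Why: Silyl ether cleavage by buffered hydrogen fluoride removes the silyl group without conjugate addition to the α-methylene lactone or ester cleavage.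

**Compound list**
1 | (2E)-but-2-ene-1,4-diol | OC/C=C/CO | starting material
2 | (2E)-4-[(tert-butyldiphenylsilyl)oxy]but-2-en-1-ol | OC/C=C/CO[Si](c1ccccc1)(c1ccccc1)C(C)(C)C | intermediate
3 | {[(2E)-4-bromobut-2-en-1-yl]oxy}(tert-butyl)diphenylsilane | BrC/C=C/CO[Si](c1ccccc1)(c1ccccc1)C(C)(C)C | intermediate
4 | 2-(2-bromoethyl)-1,3-dioxolane | BrCCC1OCCO1 | starting material
5 | [2-(1,3-dioxolan-2-yl)ethyl]magnesium bromide | Br[Mg]CCC1OCCO1 | intermediate (not isolated)
6 | 2-[(3S)-3-{[(tert-butyldiphenylsilyl)oxy]methyl}pent-4-en-1-yl]-1,3-dioxolane | C=C[C@@H](CO[Si](c1ccccc1)(c1ccccc1)C(C)(C)C)CCC1OCCO1 | intermediate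
7 | (4S)-4-{[(tert-butyldiphenylsilyl)oxy]methyl}hex-5-enal | C=C[C@@H](CO[Si](c1ccccc1)(c1ccccc1)C(C)(C)C)CCC=O | intermediate
8 | methyl 2-(diethoxyphosphoryl)acetate | COC(=O)CP(=O)(OCC)OCC | starting material
9 | 3-bromoprop-1-ene | C=CCBr | starting material
10 | methyl 2-(diethoxyphosphoryl)pent-4-enoate (racemic) | COC(=O)C(CC=C)P(=O)(OCC)OCC | intermediate
11 | methyl 2-(diethoxyphosphoryl)-3-(1,2,4-trioxolan-3-yl)propanoate | COC(=O)C(CC1OCOO1)P(=O)(OCC)OCC | intermediate (not isolated)
12 | methyl 2-(diethoxyphosphoryl)-4-oxobutanoate (racemic) | COC(=O)C(CC=O)P(=O)(OCC)OCC | intermediate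
13 | prop-2-enal | C=CC=O | starting material
14 | tert-butyl prop-2-enoate | C=CC(=O)OC(C)(C)C | starting material
15 | tert-butyl 3-hydroxy-2-methylidenepent-4-enoate (racemic) | C=CC(O)C(=C)C(=O)OC(C)(C)C | intermediate
16 | tert-butyl (2Z)-2-(bromomethyl)penta-2,4-dienoate | C=C/C=C(\CBr)C(=O)OC(C)(C)C | intermediate
17 | 1-tert-butyl 7-methyl (3R,4R)-6-(diethoxyphosphoryl)-3-ethenyl-2-methylidene-4-[(trimethylsilyl)oxy]heptanedioate (both C6 epimers) | COC(=O)C(P(=O)(OCC)OCC)C[C@@H](O[Si](C)(C)C)[C@@H](C(=C)C(=O)OC(C)(C)C)C=C | intermediate (not isolated)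
18 | 1-tert-butyl 7-methyl (3R,4R)-6-(diethoxyphosphoryl)-3-ethenyl-4-hydroxy-2-methylideneheptanedioate (both C6 epimers) | COC(=O)C(P(=O)(OCC)OCC)C[C@@H](O)[C@@H](C(=C)C(=O)OC(C)(C)C)C=C | intermediate
19 | (2R)-2-methylbutanoic acid | CC[C@@H](C)C(=O)O | starting material
20 | O-[(2R)-2-methylbutanoyl]-N,N'-diisopropylisourea | CC[C@@H](C)C(=O)OC(=NC(C)C)NC(C)C | intermediate (not isolated)
21 | 1-tert-butyl 7-methyl (3R,4R)-6-(diethoxyphosphoryl)-3-ethenyl-2-methylidene-4-{[(2R)-2-methylbutanoyl]oxy}heptanedioate (both C6 epimers) | COC(=O)C(P(=O)(OCC)OCC)C[C@@H](OC(=O)[C@H](C)CC)[C@@H](C(=C)C(=O)OC(C)(C)C)C=C | intermediate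
22 | 1-tert-butyl 7-methyl (3R,4R,6E)-6-[(4S)-4-{[(tert-butyldiphenylsilyl)oxy]methyl}hex-5-en-1-ylidene]-3-ethenyl-2-methylidene-4-{[(2R)-2-methylbutanoyl]oxy}heptanedioate | C=C[C@@H](CO[Si](c1ccccc1)(c1ccccc1)C(C)(C)C)CC/C=C(/C(=O)OC)C[C@@H](OC(=O)[C@H](C)CC)[C@@H](C(=C)C(=O)OC(C)(C)C)C=C | intermediate
23 | methyl (1E,5S,6Z,8R,9R)-8-[3-(tert-butoxy)-3-oxoprop-1-en-2-yl]-5-{[(tert-butyldiphenylsilyl)oxy]methyl}-9-{[(2R)-2-methylbutanoyl]oxy}cyclodeca-1,6-diene-1-carboxylate | C=C(C(=O)OC(C)(C)C)[C@H]1/C=C\[C@@H](CO[Si](c2ccccc2)(c2ccccc2)C(C)(C)C)CC/C=C(/C(=O)OC)C[C@H]1OC(=O)[C@H](C)CC | intermediate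
24 | methyl (3aS,4R,6E,10S,11aR)-10-{[(tert-butyldiphenylsilyl)oxy]methyl}-3-methylidene-4-{[(2R)-2-methylbutanoyl]oxy}-2-oxo-2,3,3a,4,5,8,9,10,11,11a-decahydrocyclodeca[b]furan-6-carboxylate | C=C1C(=O)O[C@@H]2C[C@@H](CO[Si](c3ccccc3)(c3ccccc3)C(C)(C)C)CC/C=C(/C(=O)OC)C[C@@H](OC(=O)[C@H](C)CC)[C@@H]12 | intermediate
25 | methyl (3aS,4R,6E,10S,11aR)-10-(hydroxymethyl)-3-methylidene-4-{[(2R)-2-methylbutanoyl]oxy}-2-oxo-2,3,3a,4,5,8,9,10,11,11a-decahydrocyclodeca[b]furan-6-carboxylate (CNP0141952.4) | C=C1C(=O)O[C@@H]2C[C@@H](CO)CC/C=C(/C(=O)OC)C[C@@H](OC(=O)[C@H](C)CC)[C@@H]12 | target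

**Step count and risks**

Total: 14 steps. Longest linear sequence: 8 steps (5, 6, 9, 10, 11, 12, 13, 14 from 8; equally 1, 2, 3, 4, 11, 12, 13, 14 from 1).

The three steps most likely to fail:

Step 13, the proposed new hydrolactonisation. The 1,2-disubstituted alkene may be too weakly activated for attack by an ester oxygen, the alkylplatinum intermediate may undergo β-hydride elimination, or the 1,6-diene may chelate the metal. The fallback uses known chemistry only and sets out from 23. CF3CO2H in CH2Cl2 at 0 °C cleaves the tert-butyl ester to the acrylic acid F1. Kinetic iodolactonisation (I2, NaHCO3, MeCN/H2O, 0 °C) then closes the lactone 5-exo and anti, under the same conformational control, to the iodolactone F2. Radical deiodination with Bu3SnH, catalytic (PhSe)2 and Et3B/air at rt (fast hydrogen transfer to outrun transannular 5-exo cyclisation onto the enoate) comes back to the route at 24.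

Step 12, the ring-closing metathesis. Oligomerisation or engagement of the acrylate could erode the yield of the ten-membered ring. The fallback changes the ring-closing bond and sets out from 21 and 7. Cross-metathesis of their vinyl groups (7 in excess, same ruthenium catalyst, CH2Cl2, 40 °C) gives the linear phosphonate aldehyde F3. Intramolecular Horner–Wadsworth–Emmons olefination (LiCl, DBU, MeCN, 1 mM, slow addition) closes C1=C10 to the E-configured macrocycle F4. Under the conditions of step 13, F4 comes back to the route at 24, because C5 becomes a methylene group and the alkene geometry is erased.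

Step 9, the asymmetric allylation. A γ-vinyl donor lies outside the demonstrated scope of the chromium catalyst, and enantioselectivity or the γ-regiochemistry of the pentadienyl species may fall short. The fallback gives up catalyst control and sets out from 12 and 16. An indium-mediated Barbier reaction (In powder, THF/H2O, rt), which is reliably syn-selective for Z bromides, gives racemic syn alcohol, that is 18 together with the mirror-image alcohol F5. Esterification with 19 as in step 10 gives 21 and the diastereomeric ester F6. Both are carried through steps 11 and 12 via the diastereomeric tetraene F7, and the diastereomeric macrocycle F8 is removed by chromatography, coming back to the route at 23 at the cost of half the material.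

**Further compounds**
F1 | step 13 | 2-[(1R,2Z,4S,7E,10R)-4-{[(tert-butyldiphenylsilyl)oxy]methyl}-8-(methoxycarbonyl)-10-{[(2R)-2-methylbutanoyl]oxy}cyclodeca-2,7-dien-1-yl]prop-2-enoic acid | C=C(C(=O)O)[C@H]1/C=C\[C@@H](CO[Si](c2ccccc2)(c2ccccc2)C(C)(C)C)CC/C=C(/C(=O)OC)C[C@H]1OC(=O)[C@H](C)CC
F2 | step 13 | iodolactone: 24 carrying iodine at C-11 (germacrane C5), anti to the lactone oxygen on C-11a | C=C1C(=O)O[C@@H]2[C@@H](I)[C@@H](CO[Si](c3ccccc3)(c3ccccc3)C(C)(C)C)CC/C=C(/C(=O)OC)C[C@@H](OC(=O)[C@H](C)CC)[C@@H]12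
F3 | step 12 | 1-tert-butyl 7-methyl (3R,4R)-3-[(1E,3S)-3-{[(tert-butyldiphenylsilyl)oxy]methyl}-6-oxohex-1-en-1-yl]-6-(diethoxyphosphoryl)-2-methylidene-4-{[(2R)-2-methylbutanoyl]oxy}heptanedioate | COC(=O)C(P(=O)(OCC)OCC)C[C@@H](OC(=O)[C@H](C)CC)[C@@H](C(=C)C(=O)OC(C)(C)C)/C=C/[C@@H](CO[Si](c1ccccc1)(c1ccccc1)C(C)(C)C)CCC=O
F4 | step 12 | methyl (1E,5S,6E,8R,9R)-8-[3-(tert-butoxy)-3-oxoprop-1-en-2-yl]-5-{[(tert-butyldiphenylsilyl)oxy]methyl}-9-{[(2R)-2-methylbutanoyl]oxy}cyclodeca-1,6-diene-1-carboxylate | C=C(C(=O)OC(C)(C)C)[C@H]1/C=C/[C@@H](CO[Si](c2ccccc2)(c2ccccc2)C(C)(C)C)CC/C=C(/C(=O)OC)C[C@H]1OC(=O)[C@H](C)CC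
F5 | step 9 | 1-tert-butyl 7-methyl (3S,4S)-6-(diethoxyphosphoryl)-3-ethenyl-4-hydroxy-2-methylideneheptanedioate | COC(=O)C(P(=O)(OCC)OCC)C[C@H](O)[C@H](C(=C)C(=O)OC(C)(C)C)C=C
F6 | step 9 | 1-tert-butyl 7-methyl (3S,4S)-6-(diethoxyphosphoryl)-3-ethenyl-2-methylidene-4-{[(2R)-2-methylbutanoyl]oxy}heptanedioate | COC(=O)C(P(=O)(OCC)OCC)C[C@H](OC(=O)[C@H](C)CC)[C@H](C(=C)C(=O)OC(C)(C)C)C=C
F7 | step 9 | 1-tert-butyl 7-methyl (3S,4S,6E)-6-[(4S)-4-{[(tert-butyldiphenylsilyl)oxy]methyl}hex-5-en-1-ylidene]-3-ethenyl-2-methylidene-4-{[(2R)-2-methylbutanoyl]oxy}heptanedioate | C=C[C@@H](CO[Si](c1ccccc1)(c1ccccc1)C(C)(C)C)CC/C=C(/C(=O)OC)C[C@H](OC(=O)[C@H](C)CC)[C@H](C(=C)C(=O)OC(C)(C)C)C=C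
F8 | step 9 | methyl (1E,5S,6Z,8S,9S)-8-[3-(tert-butoxy)-3-oxoprop-1-en-2-yl]-5-{[(tert-butyldiphenylsilyl)oxy]methyl}-9-{[(2R)-2-methylbutanoyl]oxy}cyclodeca-1,6-diene-1-carboxylate | C=C(C(=O)OC(C)(C)C)[C@@H]1/C=C\[C@@H](CO[Si](c2ccccc2)(c2ccccc2)C(C)(C)C)CC/C=C(/C(=O)OC)C[C@@H]1OC(=O)[C@H](C)CC
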